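**Retrosynthetic overview**

1. The target comes from a monocyclic sulfonyl acetate by removing an allylic p-tolylsulfonyl group (C9) and an acetate; no ring or stereocentre is touched.
2. Key disconnection: the cyclohexanol ring is opened back to the complete open-chain all-E C25 pentaene. In the forward sense this is a proton-initiated, water-terminated chair cyclisation (H+ to C18, C14–C19 bond, H2O to C15), the way the geranylfarnesyl chain is thought to be cyclised in nature. Both stereocentres are set here by a chiral confined Brønsted acid.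
3. The C9 sulfone left over from chain assembly serves as a built-in stop: it deactivates the 10,11-alkene, so the cascade ends after one ring.
4. The open-chain C25 pentaene comes from C8–C9 alkylation of farnesyl p-tolyl sulfone (from (E,E)-farnesol) with 8-bromogeranyl acetate (from geranyl acetate by allylic oxidation and bromination).
5. Ring order: one ring only (the cyclohexanol), formed in step 5 of 6.

Assumption: the (S,S) antipode of the acid in step 5 is taken as the one that gives the (1S,2S) ring; should it give the mirror image, the (R,R) acid is used and nothing else changes.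

**Route**

Step 1
Reactants: 1 geranyl acetate
Product: 2 (2E,6E)-8-hydroxygeranyl acetate
Conditions: SeO2 (0.1 equiv), t-BuOOH (3 equiv), salicylic acid (0.1 equiv), CH2Cl2, 0 °C → rt
Reagents that add atoms: tert-butyl hydroperoxide, CC(C)(C)OO (terminal oxidant; its O is relayed through catalytic selenium dioxide, O=[Se]=O)
Why: Selenium dioxide allylic oxidation (ene reaction then [2,3]-sigmatropic shift) attacks the more electron-rich 6,7-alkene at its E-methyl group, so the new CH2OH is E and the acetate-deactivated 2,3-alkene is left alone.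

Step 2
Reactants: 2 (2E,6E)-8-hydroxygeranyl acetate
Product: 3 (2E,6E)-8-bromogeranyl acetate
Conditions: CBr4, PPh3, CH2Cl2, 0 °C
Reagents that add atoms: carbon tetrabromide, BrC(Br)(Br)Br
Why: Appel bromination, in which bromide displaces the alkoxyphosphonium at the primary carbon by SN2, so there is no allylic shift, the 6E geometry is kept and the acetate is untouched.

Step 3
Reactants: 4 (2E,6E)-farnesol
Product: 6 (2E,6E)-farnesyl p-tolyl sulfone, via farnesyl bromide 5 (not isolated)
Conditions: PBr3 (0.4 equiv), THF, −10 °C; then p-TolSO2Na (2.5 equiv), DMF, 0 °C → rt, same flask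
Reagents that add atoms: sodium p-toluenesulfinate, Cc1ccc(cc1)S(=O)[O-].[Na+]
Why: PBr3 turns the primary allylic alcohol into the bromide and the soft sulfinate sulfur then displaces bromide by SN2 at the primary carbon (S-alkylation), so both E alkenes are carried through unchanged.

Step 4
Reactants: 6 (2E,6E)-farnesyl p-tolyl sulfone; 3 (2E,6E)-8-bromogeranyl acetate
Product: 8 open-chain all-E C25 9-sulfonyl pentaenyl acetate (racemic at C9), via lithio sulfone 7 (not isolated)
Conditions: n-BuLi (1.0 equiv), THF, −78 °C; then 3 (1.05 equiv), THF–DMPU, −78 → −30 °C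
Reagents that add atoms: none
Why: Sulfone-carbanion allyl–allyl coupling (Biellmann/Julia-type alkylation), in which the α-lithio allyl sulfone reacts at its α-carbon with the primary allylic bromide by SN2 faster than it attacks the acetate at −78 °C, giving the head-to-tail C8–C9 bond with all E alkenes intact and a racemic C9 centre that is erased in step 6.

Step 5
Reactants: 8 open-chain all-E C25 9-sulfonyl pentaenyl acetate
Product: 10 (1S,2S)-monocyclic hydroxy sulfonyl acetate (both C9 epimers), via ring-A cation 9 (not isolated)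
Conditions: (S,S)-IDPi acid HN[P(=NSO2C6F5)(O2C20H10Ar2)]2, Ar = spiro[cyclopentane-1,9′-fluoren]-2′-yl at the 3,3′-positions of each (S)-binaphthyl (5 mol %), H2O (5 equiv), (CF3)3COH, −10 °C; Et3N quench
Reagents that add atoms: water, O
Why: Proposed new method: a confined chiral Brønsted acid in a fluorinated alcohol protonates the exposed terminal 18,19-alkene with π-participation of the 14E-alkene through a chair transition state (C14–C19 bond); the C9 sulfonyl and C1 acetoxy groups inductively switch off the 10,11- and 2,3-alkenes, so cation 9 cannot close a second ring and is captured by water anti to the new C–C bond (equatorial OH, trans to the side chain, as dictated by the E alkene), while the chiral anion fixes the face of protonation and hence (1S,2S); the closest known reaction types are the IDPi/fluoroalcohol-catalysed enantioselective proton-initiated cyclisation of homofarnesol to ambroxide (hydroxyl-terminated) and the water trapping of the monocyclic cation in the Hg(OTf)2-induced cyclisation of farnesyl sulfone.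

Step 6
Reactants: 10 (1S,2S)-monocyclic hydroxy sulfonyl acetate
Product: 12 preluffariellolide A, via sulfonyl diol 11 (not isolated)
Conditions: LiBHEt3 (6 equiv), THF, 0 °C, 20 min; then PdCl2(dppp) (5 mol %; dppp = Ph2P(CH2)3PPh2), 0 °C → rt; aq. NH4Cl
Reagents that add atoms: none
Why: Excess LiBHEt3 first cleaves the acetate to the alkoxide (leaving no allylic C–O bond that zerovalent palladium could ionise), then palladium-catalysed hydride desulfonylation of the allylic sulfone (π-allyl palladium hydride, hydride delivered to the less hindered C9 terminus) removes the sulfonyl group with the 10E alkene kept in place and both ring stereocentres untouched.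

**Compound list**

1 | geranyl acetate, (2E)-3,7-dimethylocta-2,6-dien-1-yl acetate | CC(=O)OC/C=C(\C)CCC=C(C)C | starting material
2 | (2E,6E)-8-hydroxy-3,7-dimethylocta-2,6-dien-1-yl acetate | CC(=O)OC/C=C(\C)CC/C=C(\C)CO | intermediate
3 | (2E,6E)-8-bromo-3,7-dimethylocta-2,6-dien-1-yl acetate | CC(=O)OC/C=C(\C)CC/C=C(\C)CBr | intermediate
4 | (2E,6E)-farnesol, (2E,6E)-3,7,11-trimethyldodeca-2,6,10-trien-1-ol | OC/C=C(\C)CC/C=C(\C)CCC=C(C)C | starting material
5 | (2E,6E)-farnesyl bromide (not isolated) | BrC/C=C(\C)CC/C=C(\C)CCC=C(C)C | intermediate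
6 | (2E,6E)-farnesyl p-tolyl sulfone, 1-methyl-4-{[(2E,6E)-3,7,11-trimethyldodeca-2,6,10-trien-1-yl]sulfonyl}benzene | Cc1ccc(cc1)S(=O)(=O)C/C=C(\C)CC/C=C(\C)CCC=C(C)C | intermediate
7 | α-lithio derivative of 6, C1 carbanion as lithium salt (not isolated) | [Li+].Cc1ccc(cc1)S(=O)(=O)[CH-]/C=C(\C)CC/C=C(\C)CCC=C(C)C | intermediate
8 | (2E,6E,10E,14E)-3,7,11,15,19-pentamethyl-9-(p-tolylsulfonyl)icosa-2,6,10,14,18-pentaen-1-yl acetate, racemic at C9 | CC(=O)OC/C=C(\C)CC/C=C(\C)CC(S(=O)(=O)c1ccc(C)cc1)/C=C(\C)CC/C=C(\C)CCC=C(C)C | intermediate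
9 | ring-A tertiary cation: (R)-trimethyl-substituted cyclohexyl cation at C15, ion-paired with the IDPi anion (not isolated) | CC(=O)OC/C=C(\C)CC/C=C(\C)CC(S(=O)(=O)c1ccc(C)cc1)/C=C(\C)CC[C@H]1C(C)(C)CCC[C+]1C | intermediate
10 | (2E,6E,10E)-13-[(1S,2S)-2-hydroxy-2,6,6-trimethylcyclohexyl]-3,7,11-trimethyl-9-(p-tolylsulfonyl)trideca-2,6,10-trien-1-yl acetate, both C9 epimers | CC(=O)OC/C=C(\C)CC/C=C(\C)CC(S(=O)(=O)c1ccc(C)cc1)/C=C(\C)CC[C@H]1C(C)(C)CCC[C@]1(C)O | intermediate
11 | (2E,6E,10E)-13-[(1S,2S)-2-hydroxy-2,6,6-trimethylcyclohexyl]-3,7,11-trimethyl-9-(p-tolylsulfonyl)trideca-2,6,10-trien-1-ol, present as its lithium alkoxide (not isolated) | OC/C=C(\C)CC/C=C(\C)CC(S(=O)(=O)c1ccc(C)cc1)/C=C(\C)CC[C@H]1C(C)(C)CCC[C@]1(C)O | intermediate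
12 | preluffariellolide A, (1S,2S)-2-[(3E,7E,11E)-13-hydroxy-3,7,11-trimethyltrideca-3,7,11-trien-1-yl]-1,3,3-trimethylcyclohexan-1-ol | OC/C=C(\C)CC/C=C(\C)CC/C=C(\C)CC[C@H]1C(C)(C)CCC[C@]1(C)O | target

**Totals and risks**

Total step count: 6. Longest linear sequence: 5 steps (1 → 2 → 3 → 8 → 10 → 12); the farnesol branch joins after one step.

Most likely to fail, first: step 5. The cation may lose a proton to give cyclohexene isomers instead of taking up water, an internal alkene may be protonated, and the level and sense of enantioselection are untested for this substrate. The fallback moves the ring formation to a small substrate where an enantioselective proton-initiated monocyclisation with oxygen capture is established, and joins the chain afterwards. It sets out from bromide 3 and comes back at 10. Purchased (E)-geranylacetone F1 is cyclised by the squalene–hopene cyclase of Alicyclobacillus acidocaldarius (protein biocatalyst as E. coli whole cells, citrate buffer pH 6, 30 °C) to the trans-fused bicyclic enol ether F2. Dilute HCl in aqueous THF opens it to hydroxy ketone F3. Horner–Wadsworth–Emmons olefination (triethyl phosphonoacetate, NaH, THF) gives E-enoate F4 after removal of the minor Z isomer. i-Bu2AlH in CH2Cl2 at −78 °C gives allylic alcohol F5. MsCl, LiCl and s-collidine in DMF at 0 °C convert only the primary hydroxyl into allylic chloride F6, and p-TolSO2Na added to the same flask gives hydroxy sulfone F7. Its dianion (n-BuLi, 2 equiv, THF, −78 °C) is alkylated with 3 to give 10, and step 6 follows as written.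

Second: step 6. Palladium hydride could shift or isomerise the 10,11-alkene, or cleave the allylic C1–O bond if acetate cleavage is not complete before the palladium is added. The fallback separates the two events and replaces the π-allyl hydride transfer by single-electron C–S cleavage. It sets out from 10 and comes back at 12. K2CO3 in MeOH at rt gives diol 11, now isolated, and Li in EtNH2/THF at −78 °C removes the sulfonyl group from the free diol to give 12. This fallback makes no new compound (F0).

Third: step 4. The lithiated sulfone may attack the acetate of 3 or be quenched by it. The fallback removes the ester before the C–C bond is made and puts it back afterwards. It sets out from 3 and comes back at 8. i-Bu2AlH (2.2 equiv, CH2Cl2, −78 °C) cleaves the acetate of 3 to bromo alcohol F8. This is converted into its lithium alkoxide (n-BuLi, 1 equiv, −78 °C) and alkylated by lithio sulfone 7 to give C25 sulfonyl alcohol F9. Ac2O, pyridine and DMAP return 8.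

**Further compounds**

F1 | step 5 | (E)-geranylacetone, (5E)-6,10-dimethylundeca-5,9-dien-2-one (purchased) | CC(=O)CC/C=C(\C)CCC=C(C)C
F2 | step 5 | (4aS,8aS)-2,5,5,8a-tetramethyl-4a,5,6,7,8,8a-hexahydro-4H-chromene | CC1=CC[C@H]2C(C)(C)CCC[C@]2(C)O1
F3 | step 5 | 4-[(1S,2S)-2-hydroxy-2,6,6-trimethylcyclohexyl]butan-2-one | CC(=O)CC[C@H]1C(C)(C)CCC[C@]1(C)O
F4 | step 5 | ethyl (2E)-5-[(1S,2S)-2-hydroxy-2,6,6-trimethylcyclohexyl]-3-methylpent-2-enoate | CCOC(=O)/C=C(\C)CC[C@H]1C(C)(C)CCC[C@]1(C)O
F5 | step 5 | (2E)-5-[(1S,2S)-2-hydroxy-2,6,6-trimethylcyclohexyl]-3-methylpent-2-en-1-ol | OC/C=C(\C)CC[C@H]1C(C)(C)CCC[C@]1(C)O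
F6 | step 5 | (1S,2S)-2-[(3E)-5-chloro-3-methylpent-3-en-1-yl]-1,3,3-trimethylcyclohexan-1-ol | ClC/C=C(\C)CC[C@H]1C(C)(C)CCC[C@]1(C)O
F7 | step 5 | (1S,2S)-1,3,3-trimethyl-2-[(3E)-3-methyl-5-(p-tolylsulfonyl)pent-3-en-1-yl]cyclohexan-1-ol | Cc1ccc(cc1)S(=O)(=O)C/C=C(\C)CC[C@H]1C(C)(C)CCC[C@]1(C)O
F0 | step 6 | none | none
F8 | step 4 | (2E,6E)-8-bromo-3,7-dimethylocta-2,6-dien-1-ol | OC/C=C(\C)CC/C=C(\C)CBr
F9 | step 4 | (2E,6E,10E,14E)-3,7,11,15,19-pentamethyl-9-(p-tolylsulfonyl)icosa-2,6,10,14,18-pentaen-1-ol, racemic at C9 | OC/C=C(\C)CC/C=C(\C)CC(S(=O)(=O)c1ccc(C)cc1)/C=C(\C)CC/C=C(\C)CCC=C(C)C
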